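**Retrosynthetic overview**

Lettering: top unit = rings A (benzo), C (pyran), B (catechol); middle unit = D, F, E; bottom unit = G, I, H. The last operations are methanolysis of one acetate and hydrogenolysis of fourteen benzyl ethers and one bromine cap.
Key disconnection: ring C is cut at O1–C2 and C3–C4 in a retro-[4+2] to an ortho-quinone methide (O1=C8a–C4a=C4, with C4 carried on C8 of ring D) and (Z)-2-[3,4-bis(benzyloxy)phenyl]ethenyl acetate.
Enabling feature: O1 sits on ring A ortho to C4, and C4 is doubly benzylic (rings A and D), so dehydration of an ortho-hydroxybenzhydrol unmasks the 4π oxadiene. C2 bears the electron-rich ring B, which makes C3 of a C2=C3 enol ester the nucleophilic end, and both carbinol epimers converge on one planar intermediate.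
The benzhydrol comes from C8(ring D)–C4 bond formation (aryl Grignard from an 8-iodide plus a salicylaldehyde). The D–I dimer comes from a C4(ring F)–C6(ring G) Friedel–Crafts coupling of a C4 acetal with an 8-bromo-capped nucleophile, both from (−)-epicatechin.
Ring order: rings D, E, F and G, H, I are carried intact from epicatechin, rings A and B enter as benzaldehyde-derived arenes, and ring C is the only ring formed, last among the skeletal events.

Key step: step 11

Assumption (sense of induction in step 11): which enantiomer of the phosphoric acid directs the enol acetate to the required face of 16 cannot be predicted with confidence for a substrate of this size; the route is written for the one that gives 17.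
Remark: C4 of acetal 6 is drawn as the 4β epimer; its configuration is lost on ionisation in step 6. (−)-Epicatechin, 2,4,6-trihydroxybenzaldehyde and 3,4-bis(benzyloxy)benzaldehyde are taken as commercial.

Step 1
Reactants: 1 (−)-epicatechin
Product: 2 5,7,3',4'-tetra-O-benzyl-(−)-epicatechin
Conditions: BnBr (4.4 equiv), K2CO3, DMF, 0 °C → rt
Reagents that add atoms: benzyl bromide, BrCc1ccccc1
Why: Williamson etherification of the four phenolic hydroxyls, which are far more acidic than the C3 alcohol, under mild carbonate base at low temperature so that C2 and C3 are not touched.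

Step 2
Reactants: 2 5,7,3',4'-tetra-O-benzyl-(−)-epicatechin
Product: 3 3,5,7,3',4'-penta-O-benzyl-(−)-epicatechin
Conditions: NaH, BnBr, Bu4NI (cat.), DMF, 0 °C → rt
Reagents that add atoms: benzyl bromide, BrCc1ccccc1
Why: Williamson etherification of the remaining secondary alcohol through its sodium alkoxide; no stereocentre is affected.

Step 3
Reactants: 3 3,5,7,3',4'-penta-O-benzyl-(−)-epicatechin
Product: 4 8-bromo-3,5,7,3',4'-penta-O-benzyl-(−)-epicatechin
Conditions: NBS (1.0 equiv), CH2Cl2, −78 °C → rt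
Reagents that add atoms: N-bromosuccinimide, O=C1CCC(=O)N1Br
Why: electrophilic aromatic bromination, in which C8 is the most nucleophilic position of the 5,7-dibenzyloxy ring of benzylated flavan-3-ols, gives the bromide that later caps C8 of ring G.

Step 4
Reactants: 3 3,5,7,3',4'-penta-O-benzyl-(−)-epicatechin
Product: 5 8-iodo-3,5,7,3',4'-penta-O-benzyl-(−)-epicatechin
Conditions: NIS (1.05 equiv), CH2Cl2, 0 °C, dark
Reagents that add atoms: N-iodosuccinimide, O=C1CCC(=O)N1I
Why: electrophilic aromatic iodination with the same C8 preference installs the handle for later metalation of ring D.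

Step 5
Reactants: 5 8-iodo-3,5,7,3',4'-penta-O-benzyl-(−)-epicatechin
Product: 6 4β-(2-ethoxyethoxy)-8-iodo-3,5,7,3',4'-penta-O-benzylepicatechin (2,3-cis-3,4-trans)
Conditions: DDQ, EtOCH2CH2OH, CH2Cl2, rt
Reagents that add atoms: 2-ethoxyethanol, CCOCCO
Why: DDQ benzylic oxidation (hydride abstraction at C4 to the flavan-4-yl cation stabilised by the ring oxygens) with capture by the alcohol anti to the 3-benzyloxy group should give the 4β acetal, whose configuration is erased in step 6.

Step 6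
Reactants: 6 4β-(2-ethoxyethoxy)-8-iodo-3,5,7,3',4'-penta-O-benzylepicatechin; 4 8-bromo-3,5,7,3',4'-penta-O-benzyl-(−)-epicatechin (3 equiv, excess recovered)
Product: 7 8-iodo-3,5,7,3',4'-penta-O-benzylepicatechin-(4β→6)-8-bromo-3,5,7,3',4'-penta-O-benzylepicatechin (upper unit = rings D, E, F; lower unit = rings G, H, I)
Conditions: Me3SiOTf (20 mol %), CH2Cl2, −78 °C → −40 °C; Et3N quench
Reagents that add atoms: none
Why: Lewis-acid-promoted Friedel–Crafts flavan coupling in which the acetal is ionised at C4, the only free position of ring G (C6, C8 being bromine-capped) attacks the cation anti to the pseudoaxial 3-benzyloxy group to set the 4β (3,4-trans) configuration at C4 of ring F, and the iodine at C8 of 6 suppresses self-condensation.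

Step 7
Reactants: 8 2,4,6-trihydroxybenzaldehyde
Product: 9 4,6-bis(benzyloxy)-2-hydroxybenzaldehyde
Conditions: BnBr (2.1 equiv), K2CO3, DMF, rt
Reagents that add atoms: benzyl bromide, BrCc1ccccc1
Why: Williamson etherification of the 4-hydroxyl and one ortho hydroxyl, while the last ortho hydroxyl is held back by its hydrogen bond to the formyl group.

Step 8
Reactants: 7 8-iodo-3,5,7,3',4'-penta-O-benzylepicatechin-(4β→6)-8-bromo-3,5,7,3',4'-penta-O-benzylepicatechin; 9 4,6-bis(benzyloxy)-2-hydroxybenzaldehyde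
Product: 12 8-{[4,6-bis(benzyloxy)-2-hydroxyphenyl](hydroxy)methyl}-3,5,7,3',4'-penta-O-benzylepicatechin-(4β→6)-8-bromo-3,5,7,3',4'-penta-O-benzylepicatechin (both carbinol epimers), via sodium phenoxide 10 (not isolated), via arylmagnesium chloride 11 (not isolated)
Conditions: 7: i-PrMgCl·LiCl (1.1 equiv), THF, −15 °C; 9: NaH, THF, 0 °C; combine, −15 °C → rt; aq. NH4Cl; rapid filtration through Et3N-deactivated silica
Reagents that add atoms: none
Why: iodine–magnesium exchange with i-PrMgCl·LiCl should be chemoselective for the aryl iodide of ring D (flanked by two coordinating ether oxygens) over the aryl bromide of ring G, and the aryl Grignard then adds to the chelated 2-formylphenoxide (the standard entry to ortho-hydroxybenzhydrols); the carbinol carbon forms without control, which is harmless because it becomes planar in step 11.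

Step 9
Reactants: 13 3,4-bis(benzyloxy)benzaldehyde
Product: 14 1,2-bis(benzyloxy)-4-ethynylbenzene
Conditions: dimethyl (1-diazo-2-oxopropyl)phosphonate, K2CO3, MeOH/THF, rt
Reagents that add atoms: dimethyl (1-diazo-2-oxopropyl)phosphonate (Ohira–Bestmann reagent), CC(=O)C(=[N+]=[N-])P(=O)(OC)OC
Why: the Ohira–Bestmann modification of the Seyferth–Gilbert homologation converts the aldehyde into the terminal alkyne under mild carbonate conditions that benzyl ethers tolerate.

Step 10
Reactants: 14 1,2-bis(benzyloxy)-4-ethynylbenzene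
Product: 15 (Z)-2-[3,4-bis(benzyloxy)phenyl]ethenyl acetate
Conditions: AcOH (1.2 equiv), Ru(η3-CH2C(CH3)CH2)2(Ph2P(CH2)4PPh2) (2 mol %), toluene, 65 °C
Reagents that add atoms: acetic acid, CC(=O)O
Why: ruthenium-catalysed anti-Markovnikov addition of a carboxylic acid to a terminal aryl alkyne through a ruthenium vinylidene should give the (Z)-enol ester, whose cis geometry later becomes the 2,3-cis relationship of ring C.

Step 11
Reactants: 12 8-{[4,6-bis(benzyloxy)-2-hydroxyphenyl](hydroxy)methyl}-3,5,7,3',4'-penta-O-benzylepicatechin-(4β→6)-8-bromo-3,5,7,3',4'-penta-O-benzylepicatechin (epimer mixture); 15 (Z)-2-[3,4-bis(benzyloxy)phenyl]ethenyl acetate (3 equiv)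
Product: 17 3-O-acetyl-5,7,3',4'-tetra-O-benzylepicatechin-(4β→8)-3,5,7,3',4'-penta-O-benzylepicatechin-(4β→6)-8-bromo-3,5,7,3',4'-penta-O-benzylepicatechin, via ortho-quinone methide 16 (not isolated)
Conditions: 3,3'-bis(2,4,6-triisopropylphenyl)-1,1'-binaphthyl-2,2'-diyl hydrogen phosphate (10 mol %, whichever enantiomer leads to the 2R,3R,4R configuration of ring C), 5 Å molecular sieves, toluene, −20 °C → rt
Reagents that add atoms: none
Why: Proposed new method: the phosphoric acid dehydrates either carbinol epimer of 12, with loss of one molecule of water that the molecular sieves take up, to one planar, hydrogen-bonded (E)-ortho-quinone methide 16 (a stereoconvergent entry), which is trapped by the (Z)-enol acetate 15 in an inverse-electron-demand oxa-[4+2] cycloaddition. The closest known reaction type is the chiral-phosphoric-acid-catalysed [4+2] cycloaddition of quinone methides from ortho-hydroxybenzhydrols with styrenes and enamides, here extended to a β-acyloxystyrene. Ring C closes in the [4+2] mode (4π oxadiene O1=C8a–C4a=C4 plus the 2π bond C2=C3), asynchronously, with C3–C4 bonding in the lead and O1–C2 closure (6-exo-trig capture of the incipient 4-benzyloxybenzyl cation by the phosphate-bound phenol oxygen) outrunning rotation about C2–C3. The regiochemistry needed (C3 to C4, O1 to C2) is secured by the 4-benzyloxy group of ring B, a much stronger donor than the acyloxy group, which makes the acetoxy-bearing carbon the nucleophilic end of 15. C2 and C3 are set cis by suprafacial addition to the (Z)-alkene, and C4 is set trans to C3–O (4β) by an exo approach that keeps the acetoxy group anti to ring A and clear of its peri 5-benzyloxy group. The absolute sense, for which the remote stereocentres of rings F and I and the orthogonal ring D offer little bias, rests on the chiral phosphate bound to O1–H and ion-paired with the developing cation, and the wrong-face adduct would be a separable diastereomer.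

Step 12
Reactants: 17 3-O-acetyl-5,7,3',4'-tetra-O-benzylepicatechin-(4β→8)-3,5,7,3',4'-penta-O-benzylepicatechin-(4β→6)-8-bromo-3,5,7,3',4'-penta-O-benzylepicatechin
Product: 18 5,7,3',4'-tetra-O-benzylepicatechin-(4β→8)-3,5,7,3',4'-penta-O-benzylepicatechin-(4β→6)-8-bromo-3,5,7,3',4'-penta-O-benzylepicatechin
Conditions: NaOMe (cat.), MeOH/THF, rt
Reagents that add atoms: none
Why: base-catalysed transesterification (Zemplén-type methanolysis) removes the only ester, while benzyl ethers, the aryl bromide and all stereocentres are inert to methoxide.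

Step 13
Reactants: 18 5,7,3',4'-tetra-O-benzylepicatechin-(4β→8)-3,5,7,3',4'-penta-O-benzylepicatechin-(4β→6)-8-bromo-3,5,7,3',4'-penta-O-benzylepicatechin
Product: 19 epicatechin-(4β→8)-epicatechin-(4β→6)-epicatechin (CNP0178679.3)
Conditions: H2 (1 atm), Pd(OH)2/C, Et3N (1.5 equiv), THF/MeOH/H2O, rt; filtration, Sephadex LH-20, lyophilisation
Reagents that add atoms: none
Why: heterogeneous palladium-catalysed hydrogenolysis should cleave the fourteen benzyl ethers and the C8 bromide of ring G in one operation, with Et3N taking up HBr so that the acid-labile interflavan bonds are not exposed to acid and no stereocentre is affected.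

**Compound list**

1 | (−)-epicatechin, (2R,3R)-2-(3,4-dihydroxyphenyl)chroman-3,5,7-triol | Oc1cc(O)c2c(c1)O[C@H](c1ccc(O)c(O)c1)[C@H](O)C2 | starting material
2 | 5,7,3',4'-tetra-O-benzyl-(−)-epicatechin | O(Cc3ccccc3)c1cc(OCc3ccccc3)c2c(c1)O[C@H](c1ccc(OCc3ccccc3)c(OCc3ccccc3)c1)[C@H](O)C2 | intermediate
3 | 3,5,7,3',4'-penta-O-benzyl-(−)-epicatechin | O(Cc3ccccc3)c1cc(OCc3ccccc3)c2c(c1)O[C@H](c1ccc(OCc3ccccc3)c(OCc3ccccc3)c1)[C@H](OCc3ccccc3)C2 | intermediate
4 | 8-bromo-3,5,7,3',4'-penta-O-benzyl-(−)-epicatechin | O(Cc3ccccc3)c1cc(OCc3ccccc3)c2c(c1Br)O[C@H](c1ccc(OCc3ccccc3)c(OCc3ccccc3)c1)[C@H](OCc3ccccc3)C2 | intermediate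
5 | 8-iodo-3,5,7,3',4'-penta-O-benzyl-(−)-epicatechin | O(Cc3ccccc3)c1cc(OCc3ccccc3)c2c(c1I)O[C@H](c1ccc(OCc3ccccc3)c(OCc3ccccc3)c1)[C@H](OCc3ccccc3)C2 | intermediate
6 | 4β-(2-ethoxyethoxy)-8-iodo-3,5,7,3',4'-penta-O-benzylepicatechin | O(Cc3ccccc3)c1cc(OCc3ccccc3)c2c(c1I)O[C@H](c1ccc(OCc3ccccc3)c(OCc3ccccc3)c1)[C@H](OCc3ccccc3)[C@H]2OCCOCC | intermediate
7 | 8-iodo-3,5,7,3',4'-penta-O-benzylepicatechin-(4β→6)-8-bromo-3,5,7,3',4'-penta-O-benzylepicatechin | O(Cc3ccccc3)c1cc(OCc3ccccc3)c2c(c1I)O[C@H](c1ccc(OCc3ccccc3)c(OCc3ccccc3)c1)[C@H](OCc3ccccc3)[C@H]2c1c(OCc3ccccc3)c(Br)c2c(c1OCc3ccccc3)C[C@@H](OCc3ccccc3)[C@@H](c1ccc(OCc3ccccc3)c(OCc3ccccc3)c1)O2 | intermediate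
8 | 2,4,6-trihydroxybenzaldehyde | O=Cc1c(O)cc(O)cc1O | starting material
9 | 4,6-bis(benzyloxy)-2-hydroxybenzaldehyde | O=Cc1c(O)cc(OCc2ccccc2)cc1OCc2ccccc2 | intermediate
10 | sodium 3,5-bis(benzyloxy)-2-formylphenolate | [Na+].[O-]c1cc(OCc2ccccc2)cc(OCc2ccccc2)c1C=O | intermediate
11 | arylmagnesium chloride of 7 (MgCl at C8 of ring D in place of iodine) | O(Cc3ccccc3)c1cc(OCc3ccccc3)c2c(c1[Mg]Cl)O[C@H](c1ccc(OCc3ccccc3)c(OCc3ccccc3)c1)[C@H](OCc3ccccc3)[C@H]2c1c(OCc3ccccc3)c(Br)c2c(c1OCc3ccccc3)C[C@@H](OCc3ccccc3)[C@@H](c1ccc(OCc3ccccc3)c(OCc3ccccc3)c1)O2 | intermediate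
12 | 8-{[4,6-bis(benzyloxy)-2-hydroxyphenyl](hydroxy)methyl}-3,5,7,3',4'-penta-O-benzylepicatechin-(4β→6)-8-bromo-3,5,7,3',4'-penta-O-benzylepicatechin, both carbinol epimers | O(Cc3ccccc3)c1cc(OCc3ccccc3)c2c(c1C(O)c4c(O)cc(OCc3ccccc3)cc4OCc3ccccc3)O[C@H](c1ccc(OCc3ccccc3)c(OCc3ccccc3)c1)[C@H](OCc3ccccc3)[C@H]2c1c(OCc3ccccc3)c(Br)c2c(c1OCc3ccccc3)C[C@@H](OCc3ccccc3)[C@@H](c1ccc(OCc3ccccc3)c(OCc3ccccc3)c1)O2 | intermediate
13 | 3,4-bis(benzyloxy)benzaldehyde | O=Cc1ccc(OCc2ccccc2)c(OCc2ccccc2)c1 | starting material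
14 | 1,2-bis(benzyloxy)-4-ethynylbenzene | C#Cc1ccc(OCc2ccccc2)c(OCc2ccccc2)c1 | intermediate
15 | (Z)-2-[3,4-bis(benzyloxy)phenyl]ethenyl acetate | CC(=O)O/C=C\c1ccc(OCc2ccccc2)c(OCc2ccccc2)c1 | intermediate
16 | (E)-ortho-quinone methide: 3,5-bis(benzyloxy)-6-ylidene-cyclohexa-2,4-dien-1-one whose exocyclic methine carbon is bonded to C8 of ring D of the dimer | O(Cc3ccccc3)c1cc(OCc3ccccc3)c2c(c1/C=C4/C(=O)C=C(OCc3ccccc3)C=C4OCc3ccccc3)O[C@H](c1ccc(OCc3ccccc3)c(OCc3ccccc3)c1)[C@H](OCc3ccccc3)[C@H]2c1c(OCc3ccccc3)c(Br)c2c(c1OCc3ccccc3)C[C@@H](OCc3ccccc3)[C@@H](c1ccc(OCc3ccccc3)c(OCc3ccccc3)c1)O2 | intermediate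
17 | 3-O-acetyl-5,7,3',4'-tetra-O-benzylepicatechin-(4β→8)-3,5,7,3',4'-penta-O-benzylepicatechin-(4β→6)-8-bromo-3,5,7,3',4'-penta-O-benzylepicatechin | O(Cc3ccccc3)c1cc(OCc3ccccc3)c2c(c1)O[C@H](c1ccc(OCc3ccccc3)c(OCc3ccccc3)c1)[C@H](OC(C)=O)[C@H]2c1c(OCc3ccccc3)cc(OCc3ccccc3)c2c1O[C@H](c1ccc(OCc3ccccc3)c(OCc3ccccc3)c1)[C@H](OCc3ccccc3)[C@H]2c1c(OCc3ccccc3)c(Br)c2c(c1OCc3ccccc3)C[C@@H](OCc3ccccc3)[C@@H](c1ccc(OCc3ccccc3)c(OCc3ccccc3)c1)O2 | intermediate
18 | 5,7,3',4'-tetra-O-benzylepicatechin-(4β→8)-3,5,7,3',4'-penta-O-benzylepicatechin-(4β→6)-8-bromo-3,5,7,3',4'-penta-O-benzylepicatechin | O(Cc3ccccc3)c1cc(OCc3ccccc3)c2c(c1)O[C@H](c1ccc(OCc3ccccc3)c(OCc3ccccc3)c1)[C@H](O)[C@H]2c1c(OCc3ccccc3)cc(OCc3ccccc3)c2c1O[C@H](c1ccc(OCc3ccccc3)c(OCc3ccccc3)c1)[C@H](OCc3ccccc3)[C@H]2c1c(OCc3ccccc3)c(Br)c2c(c1OCc3ccccc3)C[C@@H](OCc3ccccc3)[C@@H](c1ccc(OCc3ccccc3)c(OCc3ccccc3)c1)O2 | intermediate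
19 | epicatechin-(4β→8)-epicatechin-(4β→6)-epicatechin (CNP0178679.3) | Oc1cc(O)c2c(c1)O[C@H](c1ccc(O)c(O)c1)[C@H](O)[C@H]2c1c(O)cc(O)c2c1O[C@H](c1ccc(O)c(O)c1)[C@H](O)[C@H]2c1c(O)cc2c(c1O)C[C@@H](O)[C@@H](c1ccc(O)c(O)c1)O2 | target

Total step count: 13. Longest linear sequence: 9 steps (steps 1, 2, 4, 5, 6, 8, 11, 12, 13).

**Steps most likely to fail**

Step 11. The cycloaddition may proceed through the endo rather than the exo approach, may take place partly on the wrong face of the quinone methide, or may go through a free benzylic cation that rotates about C2–C3 before ring closure and so loses the cis relationship; self-condensation of the quinone methide through ring A is a further drain. The fallback uses known Lewis-acid flavan coupling, sets out from 7 and 2, and returns to the route at 17. The arylmagnesium 11, generated from 7 as in step 8, is quenched with methanol and then aq. NH4Cl to give the iodine-free dimer 3,5,7,3',4'-penta-O-benzylepicatechin-(4β→6)-8-bromo-3,5,7,3',4'-penta-O-benzylepicatechin F1. Separately, 2 is acetylated (Ac2O, pyridine, DMAP) to 3-O-acetyl-5,7,3',4'-tetra-O-benzylepicatechin F2, which is oxidised (DDQ, 2-ethoxyethanol, CH2Cl2) to 3-O-acetyl-4β-(2-ethoxyethoxy)-5,7,3',4'-tetra-O-benzylepicatechin F3. Me3SiOTf-promoted Friedel–Crafts coupling of F3 with an excess of F1 should give 17, because C8 of ring D is the most nucleophilic free position, C8 of ring G is bromine-capped, and the arene attacks anti to the 3-acetoxy group.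

Step 8. The exchange may fail to discriminate fully between the iodide of ring D and the bromide of ring G, the hindered aryl Grignard may add sluggishly to the electron-rich phenoxide aldehyde, and the benzhydrol may dehydrate on isolation. The fallback changes the order of assembly, sets out from 5, and returns at 17. Monomer 5 carries no bromide, so iodine–lithium exchange with n-BuLi (THF, −78 °C) can be used to give 8-lithio-3,5,7,3',4'-penta-O-benzyl-(−)-epicatechin F4. This more reactive aryllithium is added to 10 (aq. NH4Cl work-up) to give the monomeric benzhydrol 8-{[4,6-bis(benzyloxy)-2-hydroxyphenyl](hydroxy)methyl}-3,5,7,3',4'-penta-O-benzylepicatechin F5. F5 is taken through the conditions of step 11 with 15, with loss of water, to 3-O-acetyl-5,7,3',4'-tetra-O-benzylepicatechin-(4β→8)-3,5,7,3',4'-penta-O-benzylepicatechin F6. DDQ and 2-ethoxyethanol then oxidise the only benzylic methylene (C4 of ring F; the methine C4 of ring C is tertiary and shielded by two aryl groups) to 3-O-acetyl-5,7,3',4'-tetra-O-benzylepicatechin-(4β→8)-4β-(2-ethoxyethoxy)-3,5,7,3',4'-penta-O-benzylepicatechin F7. Coupling of F7 with 4 under the conditions of step 6 gives 17.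

Step 6. Attack by the hindered, bromine-deactivated C6 of 4 on the iodine-bearing cation may be slow, so that the cation from 6 eliminates or condenses with itself through its own C6. The fallback moves the iodination to the dimer stage, sets out from 3, and returns at 7. Compound 3 is oxidised (DDQ, 2-ethoxyethanol) to 4β-(2-ethoxyethoxy)-3,5,7,3',4'-penta-O-benzylepicatechin F8, whose less hindered, iodine-free cation is coupled with a large excess of 4 (Me3SiOTf, CH2Cl2, −78 °C) to the iodine-free dimer 3,5,7,3',4'-penta-O-benzylepicatechin-(4β→6)-8-bromo-3,5,7,3',4'-penta-O-benzylepicatechin F1 (the same compound as in the first fallback). NIS then iodinates C8 of ring D, the most nucleophilic free position, to give 7.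

**Further compounds**

F1 | step 11 | 3,5,7,3',4'-penta-O-benzylepicatechin-(4β→6)-8-bromo-3,5,7,3',4'-penta-O-benzylepicatechin | O(Cc3ccccc3)c1cc(OCc3ccccc3)c2c(c1)O[C@H](c1ccc(OCc3ccccc3)c(OCc3ccccc3)c1)[C@H](OCc3ccccc3)[C@H]2c1c(OCc3ccccc3)c(Br)c2c(c1OCc3ccccc3)C[C@@H](OCc3ccccc3)[C@@H](c1ccc(OCc3ccccc3)c(OCc3ccccc3)c1)O2
F2 | step 11 | 3-O-acetyl-5,7,3',4'-tetra-O-benzylepicatechin | O(Cc3ccccc3)c1cc(OCc3ccccc3)c2c(c1)O[C@H](c1ccc(OCc3ccccc3)c(OCc3ccccc3)c1)[C@H](OC(C)=O)C2
F3 | step 11 | 3-O-acetyl-4β-(2-ethoxyethoxy)-5,7,3',4'-tetra-O-benzylepicatechin | O(Cc3ccccc3)c1cc(OCc3ccccc3)c2c(c1)O[C@H](c1ccc(OCc3ccccc3)c(OCc3ccccc3)c1)[C@H](OC(C)=O)[C@H]2OCCOCC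
F4 | step 8 | 8-lithio-3,5,7,3',4'-penta-O-benzyl-(−)-epicatechin | O(Cc3ccccc3)c1cc(OCc3ccccc3)c2c(c1[Li])O[C@H](c1ccc(OCc3ccccc3)c(OCc3ccccc3)c1)[C@H](OCc3ccccc3)C2
F5 | step 8 | 8-{[4,6-bis(benzyloxy)-2-hydroxyphenyl](hydroxy)methyl}-3,5,7,3',4'-penta-O-benzylepicatechin, both carbinol epimers | O(Cc3ccccc3)c1cc(OCc3ccccc3)c2c(c1C(O)c4c(O)cc(OCc3ccccc3)cc4OCc3ccccc3)O[C@H](c1ccc(OCc3ccccc3)c(OCc3ccccc3)c1)[C@H](OCc3ccccc3)C2
F6 | step 8 | 3-O-acetyl-5,7,3',4'-tetra-O-benzylepicatechin-(4β→8)-3,5,7,3',4'-penta-O-benzylepicatechin | O(Cc3ccccc3)c1cc(OCc3ccccc3)c2c(c1)O[C@H](c1ccc(OCc3ccccc3)c(OCc3ccccc3)c1)[C@H](OC(C)=O)[C@H]2c1c(OCc3ccccc3)cc(OCc3ccccc3)c2c1O[C@H](c1ccc(OCc3ccccc3)c(OCc3ccccc3)c1)[C@H](OCc3ccccc3)C2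
F7 | step 8 | 3-O-acetyl-5,7,3',4'-tetra-O-benzylepicatechin-(4β→8)-4β-(2-ethoxyethoxy)-3,5,7,3',4'-penta-O-benzylepicatechin | O(Cc3ccccc3)c1cc(OCc3ccccc3)c2c(c1)O[C@H](c1ccc(OCc3ccccc3)c(OCc3ccccc3)c1)[C@H](OC(C)=O)[C@H]2c1c(OCc3ccccc3)cc(OCc3ccccc3)c2c1O[C@H](c1ccc(OCc3ccccc3)c(OCc3ccccc3)c1)[C@H](OCc3ccccc3)[C@H]2OCCOCC
F8 | step 6 | 4β-(2-ethoxyethoxy)-3,5,7,3',4'-penta-O-benzylepicatechin | O(Cc3ccccc3)c1cc(OCc3ccccc3)c2c(c1)O[C@H](c1ccc(OCc3ccccc3)c(OCc3ccccc3)c1)[C@H](OCc3ccccc3)[C@H]2OCCOCC
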